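## Retrosynthetic overview
1. 15 ⇒ 13 ⇒ 12. The quinone is made last by oxidising the ring-B phenol, as the plant oxidises an isoflavan. The 7-OH stays masked as a benzyl ether until the end.
2. 12 ⇒ 9. Pyran ring C is the only ring built. The 2'-phenol O attacks the former chalcone β-carbon (C-2 oxocarbenium), and C-4 loses its oxygen through the quinone-methide cation. Both cations take hydride in one flask.
3. 9 ⇒ 8 ⇒ 7. C-3 is set directly by an enantioselective oxidative 1,2-shift of ring B (C-2 → C-3) on the chalcone with a chiral λ3-iodane. The achiral isoflavone is never formed.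
4. 7 ⇒ 4 + 5 by Claisen–Schmidt condensation. 4 ⇒ acetosyringone 1 by O-benzylation, ring bromination and Cu hydroxylation.
5. Ring order: A and B are bought, C closes in step 8, and B becomes the quinone in step 9.

Assumption: the lactate-derived λ3-iodane follows the accepted face model for styrene-type alkenes ((R,R)-reagent on the Si face of the ArCH= carbon), so the (S,S)-reagent is taken for the (S)-centre; if the measured sign is opposite, the (R,R)-reagent is used and nothing else changes.

Reagent note: (S,S)-I* is dimethyl (2S,2'S)-2,2'-{[2-(diacetoxy-λ3-iodanyl)-1,3-phenylene]bis(oxy)}dipropanoate, SMILES C[C@H](Oc1cccc(O[C@@H](C)C(=O)OC)c1I(OC(C)=O)OC(C)=O)C(=O)OC. It is a known reagent made in two operations from 2-iodoresorcinol and methyl (R)-lactate. It is not counted in the step total, and its iodoarene is recovered.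

## Route

Step 1
Reactants: 1 acetosyringone
Product: 2 1-[4-(benzyloxy)-3,5-dimethoxyphenyl]ethanone
Conditions: BnBr, K2CO3, DMF, 60 °C
Reagents that add atoms: benzyl bromide BrCc1ccccc1
Why: Williamson etherification of the only acidic OH; the benzyl group shields the easily oxidised ring-A phenol from iodine(III) in step 6 and from the phenol oxidation in step 9.

Step 2
Reactants: 2 1-[4-(benzyloxy)-3,5-dimethoxyphenyl]ethanone
Product: 3 1-[4-(benzyloxy)-2-bromo-3,5-dimethoxyphenyl]ethanone
Conditions: NBS (1.05 equiv), MeCN, 0 °C → rt, dark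
Reagents that add atoms: N-bromosuccinimide O=C1CCC(=O)N1Br
Why: Electrophilic aromatic bromination; the two free ring positions are equivalent and each lies ortho and para to a methoxy group, and the polar, acid-free, dark conditions favour ring over α-bromination.

Step 3
Reactants: 3 1-[4-(benzyloxy)-2-bromo-3,5-dimethoxyphenyl]ethanone
Product: 4 1-[4-(benzyloxy)-2-hydroxy-3,5-dimethoxyphenyl]ethanone
Conditions: Cu(acac)2 (5 mol %), oxalamide ligand BHMPO (5 mol %), LiOH·H2O (2.2 equiv), DMSO/H2O 4:1, 80 °C; then 1 M HCl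
Reagents that add atoms: lithium hydroxide [Li+].[OH-]
Why: Ullmann-type Cu-catalysed hydroxylation of an aryl bromide, helped by the ortho carbonyl group; the benzyl and methyl ethers are inert.

Step 4
Reactants: 4 1-[4-(benzyloxy)-2-hydroxy-3,5-dimethoxyphenyl]ethanone; 5 3-hydroxy-4,5-dimethoxybenzaldehyde
Product: 6 (E)-1-[4-(benzyloxy)-2-hydroxy-3,5-dimethoxyphenyl]-3-(3-hydroxy-4,5-dimethoxyphenyl)prop-2-en-1-one
Conditions: KOH (50 % aq), EtOH, rt, 48 h; then 1 M HCl
Reagents that add atoms: none
Why: Claisen–Schmidt condensation gives the E-2'-hydroxychalcone, the C6–C3–C6 precursor of all isoflavonoids; a meta-phenolate does not deactivate the aldehyde, and E1cB dehydration gives the E-alkene.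

Step 5
Reactants: 6 (E)-2'-hydroxychalcone
Product: 7 (E)-1-[2-acetoxy-4-(benzyloxy)-3,5-dimethoxyphenyl]-3-(3-acetoxy-4,5-dimethoxyphenyl)prop-2-en-1-one
Conditions: Ac2O, pyridine, DMAP (cat.), CH2Cl2, rt
Reagents that add atoms: acetic anhydride CC(=O)OC(C)=O
Why: DMAP-catalysed acetylation masks both phenols against iodine(III) and prevents early ring closure, which would lead to the achiral isoflavone.

Step 6
Reactants: 7 chalcone diacetate
Product: 8 (2S)-1-[2-acetoxy-4-(benzyloxy)-3,5-dimethoxyphenyl]-2-(3-acetoxy-4,5-dimethoxyphenyl)-3,3-dimethoxypropan-1-one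
Conditions: (S,S)-I* (1.3 equiv), TfOH (2 equiv), MeOH (10 equiv), CH2Cl2/CF3CH2OH 10:1, −78 → −30 °C; cold Et3N quench
Reagents that add atoms: methanol CO
Why: Enantioselective hypervalent-iodine oxidative rearrangement of a chalcone (the chemical counterpart of the isoflavone-synthase aryl shift): the C2-symmetric iodane adds to one alkene face at Cα, methanol adds anti at Cβ, ring B then bridges as a phenonium ion and displaces the aryl iodide with inversion at Cα, so the reagent's face choice fixes the (S)-centre (future C-3), and methanol traps the oxocarbenium ion as the dimethyl acetal, which prevents a readily enolised 1,3-dicarbonyl from forming.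

Step 7
Reactants: 8 (2S)-keto acetal
Product: 9 (1RS,2R)-1-[4-(benzyloxy)-2-hydroxy-3,5-dimethoxyphenyl]-2-(3-hydroxy-4,5-dimethoxyphenyl)-3,3-dimethoxypropan-1-ol
Conditions: LiAlH4 (3 equiv), THF, −78 → 0 °C; Rochelle salt; used crude
Reagents that add atoms: none
Why: Hydride reduction; at low temperature addition to the ketone is far faster than enolisation, so the α-aryl centre is kept (the label becomes R only through CIP priorities), both aryl acetates are cleaved, the benzyl ether and acetal are inert, and the new carbinol centre (a mixture) is erased in step 8.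

Step 8
Reactants: 9 (1RS,2R)-triol acetal
Product: 12 5-[(3S)-7-(benzyloxy)-6,8-dimethoxychroman-3-yl]-2,3-dimethoxyphenol, via phenol acetal 10 (not isolated), via 2-methoxyisoflavan 11 (not isolated)
Conditions: Et3SiH (10 equiv), TFA (15 equiv), CH2Cl2 (0.02 M), −40 → 0 °C; NaHCO3
Reagents that add atoms: none
Why: Ionic hydrogenation (Kursanov–Parnes) cascade that copies the late biosynthetic events: the electron-rich C-4 carbinol ionises to the quinone-methide-type cation and takes hydride, the 2'-phenol exchanges into the acetal to close the O1–C2 bond, and the cyclic oxocarbenium ion formed by loss of the more basic methoxy group is reduced by the large excess of silane faster than it can lose H-3, so C-3 stays (S).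

Step 9
Reactants: 12 (3S)-isoflavan phenol
Product: 13 5-[(3S)-7-(benzyloxy)-6,8-dimethoxychroman-3-yl]-2,3-dimethoxycyclohexa-2,5-diene-1,4-dione
Conditions: O2 (1 atm), Co(salen) (10 mol %), DMF, rt
Reagents that add atoms: dioxygen O=O
Why: Co(salen)-catalysed aerobic oxidation of a phenol to the p-quinone; the only free phenol sits in ring B with an open para position, ring A is fully etherified, and C-3 is not touched.

Step 10
Reactants: 13 (3S)-7-O-benzyl quinone
Product: 15 5-[(3S)-7-hydroxy-6,8-dimethoxychroman-3-yl]-2,3-dimethoxycyclohexa-2,5-diene-1,4-dione (CNP0121136.1), via hydroquinone 14 (not isolated)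
Conditions: H2 (1 atm), 10 % Pd/C, EtOAc/MeOH, rt; filter; air, SiO2, rt
Reagents that add atoms: none
Why: Hydrogenolysis of the benzyl ether also reduces the quinone to its hydroquinone, and air then re-oxidises only this hydroquinone because its potential lies far below that of the hindered ring-A phenol; the stereocentre is not involved.

## Compound list
1 | acetosyringone, 1-(4-hydroxy-3,5-dimethoxyphenyl)ethanone | CC(=O)c1cc(OC)c(O)c(OC)c1 | starting material
2 | 1-[4-(benzyloxy)-3,5-dimethoxyphenyl]ethanone | CC(=O)c1cc(OC)c(OCc2ccccc2)c(OC)c1 | intermediate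
3 | 1-[4-(benzyloxy)-2-bromo-3,5-dimethoxyphenyl]ethanone | CC(=O)c1cc(OC)c(OCc2ccccc2)c(OC)c1Br | intermediate
4 | 1-[4-(benzyloxy)-2-hydroxy-3,5-dimethoxyphenyl]ethanone | CC(=O)c1cc(OC)c(OCc2ccccc2)c(OC)c1O | intermediate
5 | 3-hydroxy-4,5-dimethoxybenzaldehyde | O=Cc1cc(O)c(OC)c(OC)c1 | starting material
6 | (E)-1-[4-(benzyloxy)-2-hydroxy-3,5-dimethoxyphenyl]-3-(3-hydroxy-4,5-dimethoxyphenyl)prop-2-en-1-one | O=C(/C=C/c1cc(O)c(OC)c(OC)c1)c1cc(OC)c(OCc2ccccc2)c(OC)c1O | intermediate
7 | (E)-chalcone diacetate (2'-OAc on ring A, 3-OAc on ring B) | CC(=O)Oc1cc(/C=C/C(=O)c2cc(OC)c(OCc3ccccc3)c(OC)c2OC(C)=O)cc(OC)c1OC | intermediate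
8 | (2S)-1-[2-acetoxy-4-(benzyloxy)-3,5-dimethoxyphenyl]-2-(3-acetoxy-4,5-dimethoxyphenyl)-3,3-dimethoxypropan-1-one | CC(=O)Oc1cc(cc(OC)c1OC)[C@H](C(=O)c1cc(OC)c(OCc2ccccc2)c(OC)c1OC(C)=O)C(OC)OC | intermediate
9 | (1RS,2R)-1-[4-(benzyloxy)-2-hydroxy-3,5-dimethoxyphenyl]-2-(3-hydroxy-4,5-dimethoxyphenyl)-3,3-dimethoxypropan-1-ol (C-1 epimers) | Oc1cc(cc(OC)c1OC)[C@H](C(O)c1cc(OC)c(OCc2ccccc2)c(OC)c1O)C(OC)OC | intermediate
10 | 3-(benzyloxy)-6-[(2S)-2-(3-hydroxy-4,5-dimethoxyphenyl)-3,3-dimethoxypropyl]-2,4-dimethoxyphenol | Oc1cc(cc(OC)c1OC)[C@H](Cc1cc(OC)c(OCc2ccccc2)c(OC)c1O)C(OC)OC | intermediate (not isolated)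
11 | 5-[(3S)-7-(benzyloxy)-2,6,8-trimethoxychroman-3-yl]-2,3-dimethoxyphenol (C-2 epimers) | Oc1cc(cc(OC)c1OC)[C@H]1C(OC)Oc2c(cc(OC)c(OCc3ccccc3)c2OC)C1 | intermediate (not isolated)
12 | 5-[(3S)-7-(benzyloxy)-6,8-dimethoxychroman-3-yl]-2,3-dimethoxyphenol | Oc1cc(cc(OC)c1OC)[C@H]1COc2c(cc(OC)c(OCc3ccccc3)c2OC)C1 | intermediate
13 | 5-[(3S)-7-(benzyloxy)-6,8-dimethoxychroman-3-yl]-2,3-dimethoxycyclohexa-2,5-diene-1,4-dione | COC1=C(OC)C(=O)C([C@H]2COc3c(cc(OC)c(OCc4ccccc4)c3OC)C2)=CC1=O | intermediate
14 | 5-[(3S)-7-hydroxy-6,8-dimethoxychroman-3-yl]-2,3-dimethoxybenzene-1,4-diol | COc1c(OC)c(O)c(cc1O)[C@H]1COc2c(cc(OC)c(O)c2OC)C1 | intermediate (not isolated)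
15 | 5-[(3S)-7-hydroxy-6,8-dimethoxy-3,4-dihydro-2H-chromen-3-yl]-2,3-dimethoxycyclohexa-2,5-diene-1,4-dione (CNP0121136.1) | COC1=C(OC)C(=O)C([C@H]2COc3c(cc(OC)c(O)c3OC)C2)=CC1=O | target

## Step count and weak points
Total step count: 10. Longest linear sequence: 10 steps from 1; aldehyde 5 enters in step 4.

**Step 6.** The 3-acetoxy-4,5-dimethoxyphenyl ring is only a moderate migrating group. The enone is a slow partner for iodine(III), and the ee may be low or may erode through acid enolisation of 8.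
- The fallback sets the centre by reduction instead of by migration. It sets out from 7 and rejoins the route at 12.
- PhI(OAc)2, TsOH and MeOH/HC(OMe)3 give the racemic keto acetal F1.
- Hot methanolic HCl removes both acetates, closes the ring and eliminates methanol to give the isoflavone F2.
- Asymmetric transfer hydrogenation with RuCl[(S,S)-TsDPEN](p-cymene) in HCO2H/Et3N first reduces the C2–C3 double bond. Dynamic kinetic resolution of the resulting isoflavanone then gives the (3S,4S)-cis-isoflavan-4-ol F3.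
- Et3SiH/TFA removes the 4-OH to give 12.

**Step 8.** Three side reactions are possible:
- The open methoxycarbenium ion may be reduced to a methyl ether.
- The cyclic cation may lose H-3, which would racemise C-3.
- Ring A may attack C-2 in a Friedel–Crafts sense.

The fallback closes the ring by SN2 displacement instead of by oxocarbenium reduction. It sets out from 9 and rejoins the route at 12.
- Et3SiH (2 equiv) and TFA (2 equiv) at −78 °C stop at 10, which is isolated.
- AcOH/H2O/THF hydrolyses the acetal to the lactol F4.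
- NaBH4 in EtOH at 0 °C reduces it through its open form to the primary alcohol F5.
- Intramolecular Mitsunobu etherification (PPh3, DIAD, THF, high dilution) gives 12.

**Step 3.** The bromide is flanked on both sides, and the methyl ketone must sit in hot hydroxide.
- The fallback goes through boron. It sets out from 3 and rejoins the route at 4.
- Miyaura borylation (B2pin2, Pd(OAc)2/SPhos, KOAc, dioxane, 90 °C) gives the pinacol boronate F6.
- Oxidation with N-methylmorpholine N-oxide (THF, 50 °C) gives 4. This oxidant is chosen over alkaline H2O2 to avoid Dakin cleavage of the o-hydroxy ketone.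

## Further compounds
F1 | step 6 | racemic 1-[2-acetoxy-4-(benzyloxy)-3,5-dimethoxyphenyl]-2-(3-acetoxy-4,5-dimethoxyphenyl)-3,3-dimethoxypropan-1-one | CC(=O)Oc1cc(cc(OC)c1OC)C(C(=O)c1cc(OC)c(OCc2ccccc2)c(OC)c1OC(C)=O)C(OC)OC
F2 | step 6 | 7-(benzyloxy)-3-(3-hydroxy-4,5-dimethoxyphenyl)-6,8-dimethoxy-4H-chromen-4-one | O=c1c(-c2cc(O)c(OC)c(OC)c2)coc2c(OC)c(OCc3ccccc3)c(OC)cc12
F3 | step 6 | (3S,4S)-7-(benzyloxy)-3-(3-hydroxy-4,5-dimethoxyphenyl)-6,8-dimethoxychroman-4-ol (cis) | Oc1cc(cc(OC)c1OC)[C@H]1COc2c(OC)c(OCc3ccccc3)c(OC)cc2[C@H]1O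
F4 | step 8 | (3S)-7-(benzyloxy)-3-(3-hydroxy-4,5-dimethoxyphenyl)-6,8-dimethoxychroman-2-ol (C-2 epimers) | Oc1cc(cc(OC)c1OC)[C@H]1C(O)Oc2c(cc(OC)c(OCc3ccccc3)c2OC)C1
F5 | step 8 | 3-(benzyloxy)-6-[(2S)-3-hydroxy-2-(3-hydroxy-4,5-dimethoxyphenyl)propyl]-2,4-dimethoxyphenol | Oc1cc(cc(OC)c1OC)[C@H](Cc1cc(OC)c(OCc2ccccc2)c(OC)c1O)CO
F6 | step 3 | 1-[4-(benzyloxy)-3,5-dimethoxy-2-(4,4,5,5-tetramethyl-1,3,2-dioxaborolan-2-yl)phenyl]ethanone | CC(=O)c1cc(OC)c(OCc2ccccc2)c(OC)c1B1OC(C)(C)C(C)(C)O1
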